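**Retrosynthetic overview** (hydrindane locants C1–C7a: C1, C2, C3 in cyclopentane ring C; C3a/C7a ring fusion; C5 spiro carbon; C7 carbinol carbon of cyclohexane ring B; ring A carbons primed, C1′ = C5)

1. Ring A is made last: gem-diprenylation at C5′, preceded by a polyketide-type annulation (bonds C6′–C5′ and C2′–C3′) of a lactone ester at C5 with the dianion of 5-methylhexane-2,4-dione. The lactone ties the axial C7 oxygen to the axial carboxyl at C5, so the two carboxyls are differentiated and the spiro configuration is fixed.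
2. The C3 tertiary alcohol comes from an exocyclic methylene by radical hydration; the lactone comes from a C7 silyl ether and a symmetric diethyl malonate at C5.
3. Rings B and C come from an acyclic malonate in one operation, an intramolecular palladium trimethylenemethane (TMM) [3+2] cycloaddition: bond C3a–C7a closes ring B, then bond C1–C2 closes ring C.
4. The feature that allows this: in ring C, the carbinol carbon C3 with its neighbours C2 and C3a is a 2-methylidenepropane-1,3-diyl unit once the alcohol is read as a hydrated exocyclic alkene. C1–C7a is then a two-carbon acceptor (a vinyl sulfone, sulfone on C1, removed later) tethered to it through C7, C6, C5 and C4.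
5. The precursor is assembled from diethyl allylmalonate, a C5 isoprenoid chloro acetate and a silyl-substituted alkenyl Grignard reagent. Its single stereocentre (C7, Shi epoxidation) controls C7a and C3a. Ring order: B and C (key step), lactone, ring A.

Key step: step 7

Assumption: (E)-4-chloro-3-methylbut-2-en-1-yl acetate, 2-bromo-3-(trimethylsilyl)prop-1-ene and the D-fructose-derived Shi ketone are taken as commercial, and the enolised β-triketone of ring A is drawn as one tautomer throughout.

**Route**

Step 1
Reactants: 1 diethyl 2-allylmalonate; 2 (E)-4-chloro-3-methylbut-2-en-1-yl acetate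
Product: 3 diethyl 2-[(2E)-4-acetoxy-2-methylbut-2-en-1-yl]-2-allylmalonate
Conditions: NaH, THF/DMF, 0 °C; then 2, NaI (cat.), rt
Reagents that add atoms: none
Why: Malonate enolate SN2 alkylation at the primary allylic chloride, which is far more reactive than the allylic acetate, so the (E)-alkene and the acetate should be kept.

Step 2
Reactants: 3 diethyl 2-[(2E)-4-acetoxy-2-methylbut-2-en-1-yl]-2-allylmalonate
Product: 4 diethyl 2-allyl-2-[(2E)-2-methyl-4-(phenylsulfonyl)but-2-en-1-yl]malonate
Conditions: PhSO2Na, Pd(PPh3)4 (3 mol%), THF/MeOH, rt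
Reagents that add atoms: sodium benzenesulfinate, [Na+].[O-]S(=O)c1ccccc1
Why: Tsuji–Trost allylic substitution in which zerovalent palladium ionises the acetate and the sulfinate attacks the unhindered primary allyl terminus; syn/anti exchange at the fully substituted terminus is slow, so the E geometry should persist.

Step 3
Reactants: 4 diethyl 2-allyl-2-[(2E)-2-methyl-4-(phenylsulfonyl)but-2-en-1-yl]malonate
Product: 5 diethyl 2-allyl-2-{[(2R,3S)-2-methyl-3-(phenylsulfonylmethyl)oxiran-2-yl]methyl}malonate
Conditions: D-fructose-derived Shi ketone (0.3 equiv), Oxone, K2CO3, Bu4NHSO4, MeCN/dimethoxymethane/aq. borate buffer (pH 10.5), 0 °C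
Reagents that add atoms: potassium peroxymonosulfate (active component of Oxone), [K+].[O-]S(=O)(=O)OO
Why: Shi asymmetric epoxidation through the spiro dioxirane transition state, which for this (E)-trisubstituted alkene should deliver oxygen to the face giving the (2R) quaternary oxirane carbon (future C7); the electron-richer trisubstituted alkene reacts well before the monosubstituted allyl group.

Step 4
Reactants: 5 diethyl 2-allyl-2-{[(2R,3S)-2-methyl-3-(phenylsulfonylmethyl)oxiran-2-yl]methyl}malonate
Product: 7 diethyl 2-allyl-2-[(2R,3E)-2-methyl-4-(phenylsulfonyl)-2-(triethylsilyloxy)but-3-en-1-yl]malonate, via lithium alkoxide 6 (not isolated)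
Conditions: LDA (1.1 equiv), THF, −78 °C; then TESOTf (1.3 equiv), −78 → −20 °C
Reagents that add atoms: triethylsilyl trifluoromethanesulfonate, CC[Si](CC)(CC)OS(=O)(=O)C(F)(F)F
Why: Base-induced β-elimination of the β,γ-epoxy sulfone (E1cB from the α-sulfonyl carbanion) gives the γ-alkoxy (E)-vinyl sulfone with the C–O bond at the quaternary carbon untouched (configuration retained); immediate silylation stops the alkoxide from lactonising onto a malonate ester, which would desymmetrise C5 too early.

Step 5
Reactants: 7 diethyl 2-allyl-2-[(2R,3E)-2-methyl-4-(phenylsulfonyl)-2-(triethylsilyloxy)but-3-en-1-yl]malonate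
Product: 8 diethyl 2-[(2R,3E)-2-methyl-4-(phenylsulfonyl)-2-(triethylsilyloxy)but-3-en-1-yl]-2-(2-oxoethyl)malonate
Conditions: O3, CH2Cl2, −78 °C (Sudan red end point); then PPh3, −78 °C → rt
Reagents that add atoms: ozone, [O-][O+]=O
Why: Ozonolysis with reductive work-up cleaves the electron-rich terminal alkene, while the electron-poor vinyl sulfone reacts much more slowly with the electrophilic ozone.

Step 6
Reactants: 8 diethyl 2-[(2R,3E)-2-methyl-4-(phenylsulfonyl)-2-(triethylsilyloxy)but-3-en-1-yl]-2-(2-oxoethyl)malonate; 9 2-bromo-3-(trimethylsilyl)prop-1-ene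
Product: 12 diethyl 2-{2-[(methoxycarbonyl)oxy]-3-[(trimethylsilyl)methyl]but-3-en-1-yl}-2-[(2R,3E)-2-methyl-4-(phenylsulfonyl)-2-(triethylsilyloxy)but-3-en-1-yl]malonate (both carbinol epimers), via Grignard reagent 10 (not isolated), via bromomagnesium alkoxide 11 (not isolated)
Conditions: 9, Mg, THF, rt (gives 10); 8, THF, −78 °C; then ClCO2Me, −78 → 0 °C
Reagents that add atoms: methyl chloroformate, COC(=O)Cl
Why: 1,2-addition of the alkenyl Grignard reagent to the aldehyde (faster at −78 °C than attack on the hindered vinyl sulfone or the neopentyl esters) and in situ acylation of the alkoxide gives the standard substituted TMM precursor; the new carbinol centre is lost on ionisation, so its configuration is irrelevant.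

Step 7
Reactants: 12 diethyl 2-{2-[(methoxycarbonyl)oxy]-3-[(trimethylsilyl)methyl]but-3-en-1-yl}-2-[(2R,3E)-2-methyl-4-(phenylsulfonyl)-2-(triethylsilyloxy)but-3-en-1-yl]malonate
Product: 14 diethyl (3aR,7R,7aS)-7-methyl-3-methylidene-1-(phenylsulfonyl)-7-(triethylsilyloxy)octahydro-5H-indene-5,5-dicarboxylate (trans-fused; C1 epimers), via allylpalladium zwitterion 13 (not isolated)
Conditions: Pd(OAc)2 (5 mol%), P(OiPr)3 (30 mol%), THF (0.01 M), reflux
Reagents that add atoms: none
Why: Zerovalent palladium (from Pd(OAc)2 and P(OiPr)3) ionises the allylic carbonate and the liberated methoxide removes the silyl group, giving a palladium–TMM zwitterion whose tethered carbon (future C3a) adds to the vinyl sulfone β-carbon (future C7a) to give 13, after which the α-sulfonyl carbanion (C1) attacks a CH2 terminus (C2) of the η3-allylpalladium cation and closes ring C through the C1–C2 bond, leaving C3 as an exocyclic methylene. The closest known reaction type is the intramolecular palladium-catalysed trimethylenemethane [3+2] cycloaddition onto tethered vinyl sulfones, which gives bicyclo[4.3.0]nonanes. Ring B closes by a 6-exo-trig conjugate addition and ring C by allylic alkylation at an allyl terminus, the two termini being equivalent so that only the methylenecyclopentane can form. C7a and C3a are set in the Michael step by the C7 stereocentre through a chair-like transition state in which the allylpalladium arm at C3a and the sulfonylmethyl arm at C7a are equatorial and the smaller OSiEt3 (not the methyl) at C7 is axial beside the axial ester at C5, which should give the trans ring fusion with H7a anti to the C7 oxygen; C1 carries the sulfone as an inconsequential epimer mixture. The step needs intramolecular over intermolecular cycloaddition and attack through the substituted TMM carbon, which high dilution, the two quaternary tether carbons (C5, C7) and the eight-membered ring required by the alternative mode should secure.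

Step 8
Reactants: 14 diethyl (3aR,7R,7aS)-7-methyl-3-methylidene-1-(phenylsulfonyl)-7-(triethylsilyloxy)octahydro-5H-indene-5,5-dicarboxylate
Product: 15 diethyl (3aR,7R,7aS)-7-methyl-3-methylidene-7-(triethylsilyloxy)octahydro-5H-indene-5,5-dicarboxylate
Conditions: SmI2 (6 equiv), HMPA, THF/MeOH, −20 °C
Reagents that add atoms: none
Why: Reductive desulfonylation of the secondary alkyl phenyl sulfone by single-electron transfer from samarium diiodide, leaving C1 as CH2; esters, silyl ether and the isolated alkene are not reduced under these conditions.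

Step 9
Reactants: 15 diethyl (3aR,7R,7aS)-7-methyl-3-methylidene-7-(triethylsilyloxy)octahydro-5H-indene-5,5-dicarboxylate
Product: 17 ethyl (3aR,5R,7R,7aS)-7-methyl-3-methylidene-octahydro-1H-indene-5-carboxylate 5,7-carbolactone (axial C5 carboxyl lactonised onto the C7 oxygen), via tetrabutylammonium alkoxide 16 (not isolated)
Conditions: TBAF, THF, 0 °C → rt
Reagents that add atoms: none
Why: Fluoride desilylation gives the axial C7 alkoxide, which in the conformationally locked trans-hydrindane is 1,3-syn-diaxial to one ester only and lactonises onto it (6-oxabicyclo[3.2.1]octan-7-one unit); this sets the C5 stereocentre, and only the diastereomer with axial C7–O can react.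

Step 10
Reactants: 17 ethyl (3aR,5R,7R,7aS)-7-methyl-3-methylidene-octahydro-1H-indene-5-carboxylate 5,7-carbolactone
Product: 18 ethyl (3S,3aR,5R,7R,7aS)-3-hydroxy-3,7-dimethyl-octahydro-1H-indene-5-carboxylate 5,7-carbolactone
Conditions: Co(acac)2 (20 mol%), PhSiH3, O2 (1 atm), THF/iPrOH, rt; then aq. Na2S2O3
Reagents that add atoms: dioxygen, O=O
Why: Mukaiyama hydration (hydrogen-atom transfer to the 1,1-disubstituted alkene, oxygen trapping of the tertiary C3 radical) gives the Markovnikov alcohol; oxygen should enter anti to the axial C3a–H bond (torsional steering, as at C17 of trans-hydrindane D rings), placing OH trans to H3a.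

Step 11
Reactants: 18 ethyl (3S,3aR,5R,7R,7aS)-3-hydroxy-3,7-dimethyl-octahydro-1H-indene-5-carboxylate 5,7-carbolactone; 19 5-methylhexane-2,4-dione
Product: 22 (3S,3aR,5S,7R,7aS)-3,4′,7-trihydroxy-3,7-dimethyl-3′-(2-methylpropanoyl)octahydrospiro[indene-5,1′-cyclohexan]-3′-ene-2′,6′-dione, via diketone dianion 20 (not isolated), via triketo ester 21 (not isolated)
Conditions: 19 (3 equiv), LDA (6.2 equiv), THF, −78 → 0 °C (gives 20); 18, −78 → 0 °C; then rt → 40 °C; aq. HCl work-up
Reagents that add atoms: none
Why: The β-diketone dianion is acylated at its terminal carbon by the strained lactone carbonyl (more electrophilic than the neighbouring neopentyl ethyl ester), and the internal active methylene of the resulting 1,3,5-triketone then undergoes an intramolecular Claisen condensation onto the ester to close ring A; the connectivity, and hence the spiro configuration, follows from the lactone/ester differentiation.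

Step 12
Reactants: 22 (3S,3aR,5S,7R,7aS)-3,4′,7-trihydroxy-3,7-dimethyl-3′-(2-methylpropanoyl)octahydrospiro[indene-5,1′-cyclohexan]-3′-ene-2′,6′-dione; 23 1-bromo-3-methylbut-2-ene (prenyl bromide)
Product: 24 (3S,3aR,5S,7R,7aS)-3,4′,7-trihydroxy-3,7-dimethyl-5′,5′-bis(3-methylbut-2-en-1-yl)-3′-(2-methylpropanoyl)octahydrospiro[indene-5,1′-cyclohexan]-3′-ene-2′,6′-dione (target)
Conditions: 23 (2.3 equiv), NaOMe, MeOH, −10 → 0 °C
Reagents that add atoms: none
Why: Double C-alkylation of the enolised acyl trione at its only unsubstituted nucleophilic ring carbon (C5′), as in the gem-diprenylation of acylphloroglucinols to hop β-acids; the tertiary alcohols are inert and the acyl-bearing carbon is not alkylated.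

**Compound list**

1 | diethyl 2-allylmalonate | C=CCC(C(=O)OCC)C(=O)OCC | starting material
2 | (E)-4-chloro-3-methylbut-2-en-1-yl acetate | CC(=O)OC/C=C(\C)CCl | starting material
3 | diethyl 2-[(2E)-4-acetoxy-2-methylbut-2-en-1-yl]-2-allylmalonate | C=CCC(C/C(C)=C/COC(C)=O)(C(=O)OCC)C(=O)OCC | intermediate
4 | diethyl 2-allyl-2-[(2E)-2-methyl-4-(phenylsulfonyl)but-2-en-1-yl]malonate | C=CCC(C/C(C)=C/CS(=O)(=O)c1ccccc1)(C(=O)OCC)C(=O)OCC | intermediate
5 | diethyl 2-allyl-2-{[(2R,3S)-2-methyl-3-(phenylsulfonylmethyl)oxiran-2-yl]methyl}malonate | C=CCC(C[C@@]1(C)O[C@@H]1CS(=O)(=O)c1ccccc1)(C(=O)OCC)C(=O)OCC | intermediate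
6 | lithium alkoxide of diethyl 2-allyl-2-[(2R,3E)-2-hydroxy-2-methyl-4-(phenylsulfonyl)but-3-en-1-yl]malonate | [Li+].C=CCC(C[C@@](C)([O-])/C=C/S(=O)(=O)c1ccccc1)(C(=O)OCC)C(=O)OCC | intermediate
7 | diethyl 2-allyl-2-[(2R,3E)-2-methyl-4-(phenylsulfonyl)-2-(triethylsilyloxy)but-3-en-1-yl]malonate | C=CCC(C[C@@](C)(O[Si](CC)(CC)CC)/C=C/S(=O)(=O)c1ccccc1)(C(=O)OCC)C(=O)OCC | intermediate
8 | diethyl 2-[(2R,3E)-2-methyl-4-(phenylsulfonyl)-2-(triethylsilyloxy)but-3-en-1-yl]-2-(2-oxoethyl)malonate | O=CCC(C[C@@](C)(O[Si](CC)(CC)CC)/C=C/S(=O)(=O)c1ccccc1)(C(=O)OCC)C(=O)OCC | intermediate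
9 | 2-bromo-3-(trimethylsilyl)prop-1-ene | C=C(Br)C[Si](C)(C)C | starting material
10 | [3-(trimethylsilyl)prop-1-en-2-yl]magnesium bromide | C=C(C[Si](C)(C)C)[Mg]Br | intermediate
11 | bromomagnesium alkoxide from addition of 10 to 8 (carbinol epimers) | C=C(C[Si](C)(C)C)C(CC(C[C@@](C)(O[Si](CC)(CC)CC)/C=C/S(=O)(=O)c1ccccc1)(C(=O)OCC)C(=O)OCC)O[Mg]Br | intermediate
12 | diethyl 2-{2-[(methoxycarbonyl)oxy]-3-[(trimethylsilyl)methyl]but-3-en-1-yl}-2-[(2R,3E)-2-methyl-4-(phenylsulfonyl)-2-(triethylsilyloxy)but-3-en-1-yl]malonate (carbinol epimers) | C=C(C[Si](C)(C)C)C(CC(C[C@@](C)(O[Si](CC)(CC)CC)/C=C/S(=O)(=O)c1ccccc1)(C(=O)OCC)C(=O)OCC)OC(=O)OC | intermediate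
13 | cyclohexane zwitterion: α-sulfonyl carbanion and allylpalladium cation of divalent palladium (phosphite ligands omitted, η3-allyl drawn as η1) | CCOC(=O)C1(C(=O)OCC)C[C@@H](C(=C)C[Pd+])[C@H]([CH-]S(=O)(=O)c2ccccc2)[C@](C)(O[Si](CC)(CC)CC)C1 | intermediate
14 | diethyl (3aR,7R,7aS)-7-methyl-3-methylidene-1-(phenylsulfonyl)-7-(triethylsilyloxy)octahydro-5H-indene-5,5-dicarboxylate (trans-fused; C1 epimers) | CCOC(=O)C1(C(=O)OCC)C[C@@H]2[C@H](C(S(=O)(=O)c3ccccc3)CC2=C)[C@](C)(O[Si](CC)(CC)CC)C1 | intermediate
15 | diethyl (3aR,7R,7aS)-7-methyl-3-methylidene-7-(triethylsilyloxy)octahydro-5H-indene-5,5-dicarboxylate | CCOC(=O)C1(C(=O)OCC)C[C@@H]2[C@H](CCC2=C)[C@](C)(O[Si](CC)(CC)CC)C1 | intermediate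
16 | tetrabutylammonium C7 alkoxide of the desilylated diester | CCOC(=O)C1(C(=O)OCC)C[C@@H]2[C@H](CCC2=C)[C@](C)([O-])C1.CCCC[N+](CCCC)(CCCC)CCCC | intermediate
17 | ethyl (3aR,5R,7R,7aS)-7-methyl-3-methylidene-octahydro-1H-indene-5-carboxylate 5,7-carbolactone | O=C1[C@@]2(C[C@@H]3[C@H](CCC3=C)[C@](C)(O1)C2)C(=O)OCC | intermediate
18 | ethyl (3S,3aR,5R,7R,7aS)-3-hydroxy-3,7-dimethyl-octahydro-1H-indene-5-carboxylate 5,7-carbolactone | O=C1[C@@]2(C[C@@H]3[C@H](CC[C@]3(C)O)[C@](C)(O1)C2)C(=O)OCC | intermediate
19 | 5-methylhexane-2,4-dione | CC(=O)CC(=O)C(C)C | starting material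
20 | dilithium dianion of 5-methylhexane-2,4-dione | [Li+].[Li+].[CH2-]C(=O)[CH-]C(=O)C(C)C | intermediate
21 | ethyl (3S,3aR,5S,7R,7aS)-3,7-dihydroxy-3,7-dimethyl-5-(6-methyl-3,5-dioxoheptanoyl)octahydro-1H-indene-5-carboxylate | CC(C)C(=O)CC(=O)CC(=O)[C@@]1(C[C@@H]2[C@H](CC[C@]2(C)O)[C@](C)(O)C1)C(=O)OCC | intermediate
22 | (3S,3aR,5S,7R,7aS)-3,4′,7-trihydroxy-3,7-dimethyl-3′-(2-methylpropanoyl)octahydrospiro[indene-5,1′-cyclohexan]-3′-ene-2′,6′-dione | C1C(=O)[C@@]2(C[C@@H]3[C@H](CC[C@]3(C)O)[C@](C)(O)C2)C(=O)C(C(=O)C(C)C)=C1O | intermediate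
23 | 1-bromo-3-methylbut-2-ene (prenyl bromide) | CC(C)=CCBr | starting material
24 | (3S,3aR,5S,7R,7aS)-3,4′,7-trihydroxy-3,7-dimethyl-5′,5′-bis(3-methylbut-2-en-1-yl)-3′-(2-methylpropanoyl)octahydrospiro[indene-5,1′-cyclohexan]-3′-ene-2′,6′-dione | CC(C)=CCC1(CC=C(C)C)C(=O)[C@@]2(C[C@@H]3[C@H](CC[C@]3(C)O)[C@](C)(O)C2)C(=O)C(C(=O)C(C)C)=C1O | target

**Totals**

Total step count: 12. Longest linear sequence: 12 steps (1 to 24).

**Steps most likely to fail**

Step 7. Intermolecular cycloaddition or oligomerisation may outrun the Michael addition at the hindered β-carbon next to the quaternary C7. The chair-like ring closure may also lose facial control, giving methyl instead of silyloxy axial or a cis ring fusion. The fallback is stepwise, sets out from 8 and comes back at 14. Wittig reaction of 8 with (1-methoxyethylidene)triphenylphosphorane should give the methyl enol ether F1, and mild acid hydrolysis (oxalic acid on wet silica) the methyl ketone F2. A base (DBU or Cs2CO3, MeCN) should then close ring B by a reversible intramolecular Michael addition of the ketone enolate to the vinyl sulfone; only the internal α-carbon (C3a) can reach in a six-membered transition state. This should give the trans-2,3-disubstituted cyclohexane F3 under thermodynamic control. Wittig methylenation (Ph3P=CH2) should give the isopropenyl compound F4, and ene-type allylic chlorination (Ca(OCl)2, CO2, CH2Cl2/H2O) the 2-(chloromethyl)allyl compound F5. LDA should then close ring C by intramolecular alkylation of the α-sulfonyl carbanion (5-exo-tet, again forming C1–C2), which gives 14.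

Step 11. The dianion may attack the ethyl ester instead of the lactone, which would invert the orientation of ring A at the spiro carbon. The opened triketone may also revert to the lactone by retro-Claisen, or the Claisen ring closure onto the neopentyl ester may stall. The fallback sets out from 18 and comes back at 22. Saponification of 18 (LiOH, aq. THF) and acidification should give the lactone acid F6, because the 1,3-diaxial hydroxy acid relactonises and leaves the equatorial carboxyl free. CDI should give the acyl imidazolide F7. C-acylation of the magnesium enolate of 19 (MgCl2, Et3N) should give the triacylmethane F8, in which the central diketone carbon is bonded to the equatorial acyl group. LDA should then make the acetyl methyl attack the lactone carbonyl (Dieckmann-type closure), giving 22 with unambiguous connectivity.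

Step 10. Oxygen trapping of the planar tertiary C3 radical may take place with poor or reversed facial selectivity. The fallback sets out from 17 and comes back at 18. Ozonolysis of the exocyclic methylene (O3; PPh3) should give the cyclopentanone F9. Addition of a methyl nucleophile that tolerates the lactone and ester (MeTi(OiPr)3, or MeMgBr with CeCl3, −78 °C) should then give 18. The carbon nucleophile enters on the face that oxygen would otherwise take, so the opposite facial preference now gives the required C3 configuration.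

**Further compounds**

F1 | step 7 | diethyl 2-(3-methoxybut-2-en-1-yl)-2-[(2R,3E)-2-methyl-4-(phenylsulfonyl)-2-(triethylsilyloxy)but-3-en-1-yl]malonate (enol ether isomers) | COC(C)=CCC(C[C@@](C)(O[Si](CC)(CC)CC)/C=C/S(=O)(=O)c1ccccc1)(C(=O)OCC)C(=O)OCC
F2 | step 7 | diethyl 2-[(2R,3E)-2-methyl-4-(phenylsulfonyl)-2-(triethylsilyloxy)but-3-en-1-yl]-2-(3-oxobutyl)malonate | CC(=O)CCC(C[C@@](C)(O[Si](CC)(CC)CC)/C=C/S(=O)(=O)c1ccccc1)(C(=O)OCC)C(=O)OCC
F3 | step 7 | diethyl (3R,4S,5R)-4-acetyl-3-methyl-... trans-cyclohexane: 4-acetyl-5-methyl-3-(phenylsulfonylmethyl)-5-(triethylsilyloxy)cyclohexane-1,1-dicarboxylate with acetyl and sulfonylmethyl trans-diequatorial and silyloxy axial | CCOC(=O)C1(C(=O)OCC)C[C@@H](C(C)=O)[C@H](CS(=O)(=O)c2ccccc2)[C@](C)(O[Si](CC)(CC)CC)C1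
F4 | step 7 | the corresponding 4-isopropenyl cyclohexane | CCOC(=O)C1(C(=O)OCC)C[C@@H](C(C)=C)[C@H](CS(=O)(=O)c2ccccc2)[C@](C)(O[Si](CC)(CC)CC)C1
F5 | step 7 | the corresponding 4-[3-chloroprop-1-en-2-yl] cyclohexane | CCOC(=O)C1(C(=O)OCC)C[C@@H](C(=C)CCl)[C@H](CS(=O)(=O)c2ccccc2)[C@](C)(O[Si](CC)(CC)CC)C1
F6 | step 11 | lactone acid: (3S,3aR,5R,7R,7aS)-3-hydroxy-3,7-dimethyl-octahydro-1H-indene-5-carboxylic acid 5,7-carbolactone | O=C1[C@@]2(C[C@@H]3[C@H](CC[C@]3(C)O)[C@](C)(O1)C2)C(=O)O
F7 | step 11 | acyl imidazolide of the lactone acid | O=C1[C@@]2(C[C@@H]3[C@H](CC[C@]3(C)O)[C@](C)(O1)C2)C(=O)n4ccnc4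
F8 | step 11 | triacylmethane: lactone bearing a 2-acetyl-4-methyl-3-oxopentanoyl group at C5 | O=C1[C@@]2(C[C@@H]3[C@H](CC[C@]3(C)O)[C@](C)(O1)C2)C(=O)C(C(C)=O)C(=O)C(C)C
F9 | step 10 | ethyl (3aR,5R,7R,7aS)-7-methyl-3-oxo-octahydro-1H-indene-5-carboxylate 5,7-carbolactone | O=C1[C@@]2(C[C@@H]3[C@H](CCC3=O)[C@](C)(O1)C2)C(=O)OCC
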